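**Strategy.** Ring A of the target (C1–C2–C3–C4–C5–C9; C1 carries the lavandulyl-type chain, C3 the aroyl group, C5 a prenyl group, C9 is the bridging ketone) is a dearomatised acylphloroglucinol. Its two alkyl-bearing carbons are spanned by the bridge C8 (CH2)–C7 (CH-prenyl)–C6 (CMe2). Cutting C1–C8 and C5–C6 together leaves a flat, fully substituted benzophenone and a three-carbon enal. Forward, the phenoxide of that benzophenone, whose only stereocentre comes from (R)-lavandulol, reacts with 3-acetoxy-3-methyl-2-methylenebutanal in a conjugate addition–elimination–conjugate addition cascade. This forges both bonds, both bridgehead quaternary centres and C7 in one flask.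

Key step: step 8

Remark: (R)-(−)-lavandulol is taken as a purchasable enantiopure alcohol (otherwise it is obtained from the commercial racemate by lipase resolution).
Remark: core numbering as in the first paragraph; O4 is the oxygen on C4; "endo" at C7 means syn to the C2–C4 bridge.

**Step 1**
Reactants: 1 3-hydroxybenzoic acid
Product: 2 3-(tosyloxy)benzoic acid
Conditions: TsCl, NaOH (aq), THF, 0 °C to rt; then HCl
Reagents that add atoms: p-toluenesulfonyl chloride, Cc1ccc(cc1)S(Cl)(=O)=O
Why: Schotten–Baumann O-sulfonylation of the phenoxide (a mixed anhydride at the carboxylate hydrolyses back) installs a phenol protecting group that should tolerate Lewis acid, amide bases, organocerium, palladium and ruthenium chemistry and is cleaved by hydroxide at the end.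

**Step 2**
Reactants: 2 3-(tosyloxy)benzoic acid; 3 5-methoxyresorcinol
Product: 5 3-(2,4-dihydroxy-6-methoxybenzoyl)phenyl tosylate, via acid chloride 4 (not isolated)
Conditions: (COCl)2, DMF (cat.), CH2Cl2, rt; then 3, AlCl3, PhNO2/CH2Cl2, 0 °C to rt
Reagents that add atoms: none
Why: Friedel–Crafts acylation (possibly through O-acylation and Fries shift) should occur para to one hydroxyl and between OH and OMe, giving the 2,4-dihydroxy-6-methoxy pattern; the minor 2,6-dihydroxy-4-methoxy isomer is removed by chromatography.

**Step 3**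
Reactants: 6 (R)-lavandulol
Product: 7 (R)-lavandulyl triflate
Conditions: Tf2O, 2,6-lutidine, CH2Cl2, −78 °C; used at once
Reagents that add atoms: triflic anhydride, O=S(=O)(OS(=O)(=O)C(F)(F)F)C(F)(F)F
Why: Triflation of a primary alcohol at low temperature does not touch the β-stereocentre, and the homoallylic sulfonate is used immediately to avoid ionisation.

**Step 4**
Reactants: 5 3-(2,4-dihydroxy-6-methoxybenzoyl)phenyl tosylate; 7 (R)-lavandulyl triflate
Product: 8 3-{2,4-dihydroxy-6-methoxy-3-[(2S)-5-methyl-2-(prop-1-en-2-yl)hex-4-enyl]benzoyl}phenyl tosylate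
Conditions: LiN(SiMe3)2 (2.2 equiv), toluene/THF, −78 °C; then 7, −78 to 0 °C
Reagents that add atoms: none
Why: C-alkylation (SN2) of the dilithium phenoxide of a 2-acylphloroglucinol by a primary triflate should take place at the ring carbon flanked by both phenoxide oxygens, the aggregated lithium salt in a weakly polar medium favouring C- over O-alkylation; the side-chain stereocentre is not involved (its descriptor becomes S only through the priority rules).

**Step 5**
Reactants: 8 lavandulyl benzophenone
Product: 9 3-{2,4-dihydroxy-6-methoxy-5-(3-methylbut-2-enyl)-3-[(2S)-5-methyl-2-(prop-1-en-2-yl)hex-4-enyl]benzoyl}phenyl tosylate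
Conditions: prenyl bromide (1.1 equiv), KOH (10 % aq), 0 °C
Reagents that add atoms: prenyl bromide, CC(C)=CCBr
Why: Classical aqueous-alkali C-prenylation of an acylphloroglucinol (SN2 at the allylic bromide, then rearomatisation) should go to the only remaining ring C–H, which is less hindered than the already substituted carbon and restores aromaticity.

**Step 6**
Reactants: 10 2-bromo-3,3-diethoxyprop-1-ene
Product: 13 3-(diethoxymethyl)-2-methylbut-3-en-2-yl acetate, via vinyllithium 11 (not isolated), via lithium alkoxide 12 (not isolated)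
Conditions: n-BuLi, THF, −78 °C; acetone; then Ac2O, −78 °C to rt
Reagents that add atoms: acetone, CC(C)=O; acetic anhydride, CC(=O)OC(C)=O
Why: Bromine–lithium exchange gives the α-lithioacrolein acetal, which adds to acetone (1,2-addition), and the tertiary lithium alkoxide is acetylated in the same flask.

**Step 7**
Reactants: 13 acetal acetate
Product: 14 3-acetoxy-3-methyl-2-methylenebutanal
Conditions: (CO2H)2, H2O/THF, 0 °C to rt
Reagents that add atoms: water, O
Why: Mild acid-catalysed acetal hydrolysis should unveil the enal without ionising the tertiary allylic acetate.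

**Step 8**
Reactants: 9 lavandulyl prenyl benzophenone; 14 3-acetoxy-3-methyl-2-methylenebutanal
Product: 16 7-endo aldehyde of the 4-O-methyl bicyclo[3.3.1]nonene-2,9-dione core, via dearomatised enal 15 (not isolated)
Conditions: 14 (1.5 equiv), CsOH·H2O, O-allyl-N-(9-anthracenylmethyl)cinchonidinium bromide (20 mol%), 4 Å MS, CH2Cl2, −50 to −20 °C; aq. NH4Cl at −50 °C
Reagents that add atoms: none
Why: The phenoxide of 9, ion-paired with the chiral ammonium cation, adds through C1 to the methylene terminus of 14 (C1–C8), the aldehyde enolate expels acetate (E1cB) to give the β,β-dimethyl enal 15, whose remaining vinylogous enolate (O–C9=C5) adds through C5 to the CMe2 terminus (C5–C6), and the new aldehyde enolate is protonated by water. The closest known reaction is the alkylative dearomatisation–annulation of 3,5-dialkylated acylphloroglucinols with this type of α-(acetoxyalkyl) enal, including its variant under cinchona phase-transfer catalysis. The C1–C8 bond forms intermolecularly, and ring B (C1–C8–C7–C6–C5–C9) then closes by a 6-endo-trig (enolendo) conjugate addition. C1 is set by the face of the planar phenoxide that the ammonium cation leaves open (reagent control, because the remote side-chain centre has little influence; the pseudo-enantiomeric cinchoninium salt is used if this cation proves mismatched, and the minor isomer is a separable diastereomer), and C5 follows from C1 because the tether can reach C5 only on the same face. C7 is set by kinetic protonation of the aldehyde enolate from the open exo face, the endo face being covered by the C2–C4 bridge and its aroyl group, which should give the 7-endo aldehyde that low temperature keeps from equilibrating. The step needs site selectivity for C1 over C5 in the first attack and for C5 over C3 in the closure: the O4 methyl ether is meant to secure both, because C1 is the only carbon flanked by two free phenoxide oxygens while C5 sits next to the twisted methoxy group, and because without an O4 enolate the aroyl-bearing C3 is deactivated and cannot be locked by a follow-up aldol; the same methyl group protects the enol for the endgame.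

**Step 9**
Reactants: 16 7-endo aldehyde
Product: 18 allylic acetate (C7–CH(OAc)–CH=CH2; both carbinol epimers), via allylic alkoxide 17 (not isolated)
Conditions: CH2=CHMgBr, CeCl3, THF, −78 °C; then Ac2O, DMAP, −78 °C to rt
Reagents that add atoms: vinylmagnesium bromide, C=C[Mg]Br; acetic anhydride, CC(=O)OC(C)=O
Why: Organocerium 1,2-addition to the hindered, enolisable aldehyde should proceed without α-deprotonation, so C7 stays endo (aryl ketone, vinylogous ester and C9 ketone are too hindered to react at −78 °C), and the alkoxide is acetylated in the flask; the new carbinol centre forms as an inconsequential mixture that is erased in step 10.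

**Step 10**
Reactants: 18 allylic acetate
Product: 19 7-endo-allyl compound
Conditions: Pd(PPh3)4 (10 mol%), HCO2NH4, 1,4-dioxane, 90 °C
Reagents that add atoms: none
Why: Palladium-catalysed formate reduction of the allylic acetate (Tsuji–Trost-type hydrogenolysis) delivers hydride to the more substituted terminus of the π-allyl complex, so the terminal alkene should result and the adjacent C7 stereocentre is untouched.

**Step 11**
Reactants: 19 7-endo-allyl compound
Product: 20 4-O-methyl 3'-O-tosyl derivative of the target
Conditions: second-generation Grubbs catalyst (H2IMes)(PCy3)Cl2Ru=CHPh (10 mol%), 2-methyl-2-butene, CH2Cl2, 40 °C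
Reagents that add atoms: 2-methyl-2-butene, CC=C(C)C
Why: Olefin cross-metathesis of the only monosubstituted alkene with 2-methyl-2-butene should give the prenyl group, while the trisubstituted prenyl alkenes and the 1,1-disubstituted isopropenyl group are unreactive and no E/Z issue arises.

**Step 12**
Reactants: 20 protected target
Product: 21 target
Conditions: LiOH·H2O (excess), 1,4-dioxane/H2O, 90 °C; then aq. NaH2PO4
Reagents that add atoms: lithium hydroxide, [Li+].[OH-]
Why: Hydroxide should cleave the vinylogous methyl ester by addition–elimination and the aryl sulfonate at sulfur (saponification), leaving the enolised β-triketone and the free phenol; no stereocentre is epimerisable because C1 and C5 are quaternary and H7 is not acidic.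

**Compound list**

1 | 3-hydroxybenzoic acid | O=C(O)c1cccc(O)c1 | starting material
2 | 3-(tosyloxy)benzoic acid | Cc1ccc(cc1)S(=O)(=O)Oc1cccc(c1)C(=O)O | intermediate
3 | 5-methoxyresorcinol | COc1cc(O)cc(O)c1 | starting material
4 | 3-(tosyloxy)benzoyl chloride | Cc1ccc(cc1)S(=O)(=O)Oc1cccc(c1)C(Cl)=O | intermediate
5 | 3-(2,4-dihydroxy-6-methoxybenzoyl)phenyl tosylate | COc1cc(O)cc(O)c1C(=O)c1cccc(OS(=O)(=O)c2ccc(C)cc2)c1 | intermediate
6 | (R)-lavandulol, (2R)-5-methyl-2-(prop-1-en-2-yl)hex-4-en-1-ol | C=C(C)[C@@H](CC=C(C)C)CO | starting material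
7 | (R)-lavandulyl triflate | C=C(C)[C@@H](CC=C(C)C)COS(=O)(=O)C(F)(F)F | intermediate
8 | 3-{2,4-dihydroxy-6-methoxy-3-[(2S)-5-methyl-2-(prop-1-en-2-yl)hex-4-enyl]benzoyl}phenyl tosylate | COc1cc(O)c(C[C@H](CC=C(C)C)C(C)=C)c(O)c1C(=O)c1cccc(OS(=O)(=O)c2ccc(C)cc2)c1 | intermediate
9 | 3-{2,4-dihydroxy-6-methoxy-5-(3-methylbut-2-enyl)-3-[(2S)-5-methyl-2-(prop-1-en-2-yl)hex-4-enyl]benzoyl}phenyl tosylate | COc1c(CC=C(C)C)c(O)c(C[C@H](CC=C(C)C)C(C)=C)c(O)c1C(=O)c1cccc(OS(=O)(=O)c2ccc(C)cc2)c1 | intermediate
10 | 2-bromo-3,3-diethoxyprop-1-ene | C=C(Br)C(OCC)OCC | starting material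
11 | (3,3-diethoxyprop-1-en-2-yl)lithium | [Li]C(=C)C(OCC)OCC | intermediate
12 | lithium 3-(diethoxymethyl)-2-methylbut-3-en-2-olate | C=C(C(OCC)OCC)C(C)(C)[O-].[Li+] | intermediate
13 | 3-(diethoxymethyl)-2-methylbut-3-en-2-yl acetate | C=C(C(OCC)OCC)C(C)(C)OC(C)=O | intermediate
14 | 3-acetoxy-3-methyl-2-methylenebutanal (2-methyl-3-methylidene-4-oxobutan-2-yl acetate) | C=C(C=O)C(C)(C)OC(C)=O | intermediate
15 | dearomatised enal: 6-(2-formyl-3-methylbut-2-enyl)-5-hydroxy-3-methoxy-6-[(2S)-lavandulyl]-4-prenyl-2-[3-(tosyloxy)benzoyl]cyclohexa-2,4-dien-1-one, quaternary carbon configured as C1 of 16 | CC(C)=C(C=O)C[C@]1(C[C@H](CC=C(C)C)C(C)=C)C(=O)C(C(=O)c2cccc(OS(=O)(=O)c3ccc(C)cc3)c2)=C(OC)C(CC=C(C)C)=C1O | intermediate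
16 | 4-methoxy-6,6-dimethyl-1-[(2S)-lavandulyl]-5-prenyl-3-[3-(tosyloxy)benzoyl]-2,9-dioxobicyclo[3.3.1]non-3-ene-7-carbaldehyde, bridgeheads as in the target, CHO endo | C=C(C)[C@@H](CC=C(C)C)C[C@@]12C[C@@H](C=O)C(C)(C)[C@@](CC=C(C)C)(C(OC)=C(C(=O)c3cccc(OS(=O)(=O)c4ccc(C)cc4)c3)C1=O)C2=O | intermediate
17 | allylic alkoxide from vinyl addition to 16 (7-endo; carbinol centre unassigned) | C=C(C)[C@@H](CC=C(C)C)C[C@@]12C[C@@H](C([O-])C=C)C(C)(C)[C@@](CC=C(C)C)(C(OC)=C(C(=O)c3cccc(OS(=O)(=O)c4ccc(C)cc4)c3)C1=O)C2=O | intermediate
18 | 7-endo-(1-acetoxyprop-2-enyl) compound (carbinol epimers) | C=C(C)[C@@H](CC=C(C)C)C[C@@]12C[C@@H](C(OC(C)=O)C=C)C(C)(C)[C@@](CC=C(C)C)(C(OC)=C(C(=O)c3cccc(OS(=O)(=O)c4ccc(C)cc4)c3)C1=O)C2=O | intermediate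
19 | 7-endo-allyl compound | C=C(C)[C@@H](CC=C(C)C)C[C@@]12C[C@@H](CC=C)C(C)(C)[C@@](CC=C(C)C)(C(OC)=C(C(=O)c3cccc(OS(=O)(=O)c4ccc(C)cc4)c3)C1=O)C2=O | intermediate
20 | 4-O-methyl 3'-O-tosyl derivative of the target (7-endo-prenyl) | C=C(C)[C@@H](CC=C(C)C)C[C@@]12C[C@@H](CC=C(C)C)C(C)(C)[C@@](CC=C(C)C)(C(OC)=C(C(=O)c3cccc(OS(=O)(=O)c4ccc(C)cc4)c3)C1=O)C2=O | intermediate
21 | (1R,5R,7R)-2-hydroxy-3-(3-hydroxybenzoyl)-6,6-dimethyl-5,7-bis(3-methylbut-2-enyl)-1-[(2S)-5-methyl-2-(prop-1-en-2-yl)hex-4-enyl]bicyclo[3.3.1]non-2-ene-4,9-dione (numbering used here) | C=C(C)[C@@H](CC=C(C)C)C[C@@]12C[C@@H](CC=C(C)C)C(C)(C)[C@@](CC=C(C)C)(C(=O)C(C(=O)c3cccc(O)c3)=C1O)C2=O | target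

**Count.** Total steps: 12. Longest linear sequence: 9 steps (1, 2, 4, 5, 8, 9, 10, 11, 12).

**Steps most likely to fail**

Step 8. The first attack may take place at C5 in place of C1, the ion pair may give too little facial bias, closure may run through C3, or the aldehyde may equilibrate to the 7-exo epimer. The fallback splits the cascade and moves control from the catalyst to separation and thermodynamics. It sets out from 9 (with 14). C-alkylation alone with LiN(SiMe3)2 (2.1 equiv) in THF at −78 °C and an acetic acid quench should give the dearomatised enal 15, now isolated; its C1 epimer and any C5-alkylated isomer are removed by chromatography. Substoichiometric KN(SiMe3)2 in THF at 65 °C (the established conditions for closure to the C5-bonded bicycle) then gives the thermodynamic 7-exo aldehyde F1. Brief enolisation of this with KN(SiMe3)2 at −78 °C and a cold acetic acid quench protonates from the exo face and comes back to the route at 16.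

Step 4. The hard triflate may alkylate the free para-phenoxide oxygen instead of carbon. The fallback forms the aryl–CH2 bond by directed ortho-metalation before the ketone exists and sets out from 3. MOMCl and i-Pr2NEt in CH2Cl2 give the bis(methoxymethyl) ether F2. n-BuLi in THF at 0 °C (lithiation between the two MOM ethers) followed by triflate 7 at −78 °C gives the lavandulyl arene F3. A second lithiation (n-BuLi, TMEDA, ring position between OMOM and OMe) and acylation with acid chloride 4 (made from 2 as in step 2) at −78 °C give the protected ketone F4. HCl in MeOH at 0 °C removes the MOM groups and comes back to the route at 8.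

Step 5. Geminal (dearomatising) prenylation at the lavandulyl-bearing carbon and O-prenylation may compete with substitution at the ring C–H. The fallback sets out from 8. Palladium-catalysed O-alkylation of the non-chelated para hydroxyl with methyl 2-methylbut-3-en-2-yl carbonate (Pd(PPh3)4, THF, rt) gives the 1,1-dimethylallyl ether F5. Aromatic Claisen rearrangement of this (PhNEt2, 130 °C) delivers the allyl unit, with allylic inversion, to the only free ortho position and comes back to the route at 9.

**Further compounds**

F1 | step 8 | 7-exo epimer of aldehyde 16 | C=C(C)[C@@H](CC=C(C)C)C[C@@]12C[C@H](C=O)C(C)(C)[C@@](CC=C(C)C)(C(OC)=C(C(=O)c3cccc(OS(=O)(=O)c4ccc(C)cc4)c3)C1=O)C2=O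
F2 | step 4 | 1-methoxy-3,5-bis(methoxymethoxy)benzene | COc1cc(OCOC)cc(OCOC)c1
F3 | step 4 | 5-methoxy-1,3-bis(methoxymethoxy)-2-[(2S)-5-methyl-2-(prop-1-en-2-yl)hex-4-enyl]benzene | COc1cc(OCOC)c(C[C@H](CC=C(C)C)C(C)=C)c(OCOC)c1
F4 | step 4 | 3-{6-methoxy-2,4-bis(methoxymethoxy)-3-[(2S)-5-methyl-2-(prop-1-en-2-yl)hex-4-enyl]benzoyl}phenyl tosylate | COc1cc(OCOC)c(C[C@H](CC=C(C)C)C(C)=C)c(OCOC)c1C(=O)c1cccc(OS(=O)(=O)c2ccc(C)cc2)c1
F5 | step 5 | 3-{2-hydroxy-6-methoxy-4-[(2-methylbut-3-en-2-yl)oxy]-3-[(2S)-5-methyl-2-(prop-1-en-2-yl)hex-4-enyl]benzoyl}phenyl tosylate | COc1cc(OC(C)(C)C=C)c(C[C@H](CC=C(C)C)C(C)=C)c(O)c1C(=O)c1cccc(OS(=O)(=O)c2ccc(C)cc2)c1
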